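Two questions stand for each of two flasks: which form of the monomer leads at the end, and how much of the charge it holds.

| flask | free monomer | pre-initiator | remark | time |
|---|---|---|---|---|
| Thursday's | 2 M | 23 mM | run made earlier |  |
| Wednesday's | 2 M | 51 mM | run made earlier |  |
| oak | 2.0 M | 34 mM |  | 4.0 min |
| alder | 2.0 M | 34 mM |  | 3.0 min |

| run | time / min | monomer in chains / % | free monomer / % |
|---|---|---|---|
| Thursday's | 0.333 | 1.1 | 100.2 |
| Thursday's | 0.667 | 1.2 | 98.1 |
| Thursday's | 1.00 | 2.8 | 97.3 |
| Thursday's | 1.33 | 3.5 | 95.0 |
| Thursday's | 1.50 | 4.6 | 93.9 |
| Thursday's | 2.00 | 8.7 | 91.9 |
| Thursday's | 2.50 | 10.5 | 90.8 |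
| Wednesday's | 0.167 | 0.3 | 100.5 |
| Wednesday's | 0.333 | 0 | 98.3 |
| Wednesday's | 0.667 | 2.8 | 97.9 |
| Wednesday's | 1.00 | 7.1 | 94.7 |
| Wednesday's | 1.33 | 8.8 | 92.1 |
| Wednesday's | 2.00 | 16.7 | 82.9 |
| Wednesday's | 2.50 | 23.2 | 76.5 |

(each reading ± 1 percentage point)

- which of these there is most of at the end, counted by the free monomer in it, oak (monomer in chains / free monomer)
- which of these there is most of at the end, counted by the free monomer in it, alder (monomer in chains / free monomer)
- final amount of the leader among these, as a percentage of the free monomer charged, in oak
- final amount of the leader among these, as a percentage of the free monomer charged, in alder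

- amounts and yields of monomer in chains count crystals too
- given per volume of solution although it is solid: crystals
- the numbers in the tables scatter by 1 percentage point (one standard deviation)
- steps that have been proposed: free monomer + living end -> monomer in chains + living end; pre-initiator -> initiator; crystals <-> monomer in chains; free monomer + initiator -> living end + monomer in chains

Let f be the fraction of the charged free monomer still free. Wednesday's last readings add up to 99.7 % of the charge, so what free monomer lost stands as monomer in chains, within the scatter. The symmetric case is the even split, f = 0.5, where the leader changes, and it serves as the mark on the scale. Distance is counted by the burn B, the natural logarithm of the charge over the free monomer left. B starts at zero, and the even split lies at 0.693.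

First take the main step alone, free monomer + living end, with a steady stock of living ends. This step is pseudo-first-order, so B climbs straight in time, with a slope proportional to that stock. Wednesday's run reads B = 0.0823 at 1.33 min and 0.268 at 2.50 min, a slope of 0.159 min⁻¹.

Now add the supply. Pre-initiator must become initiator, and initiator a living end, so the line starts late. Carried back, it reaches zero at a lag of 0.811 min, a reading with its scatter. Each pre-initiator yields one living end, so the slope scales with the charge, while the lag does not, the free monomer charge being equal. Thursday's run tests this: the line gives f = 88.6 % at 2.50 min, against a reading of 90.8 %, a miss of 2.2 percentage points with a scatter of 1 point.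

Last come the crystals. They draw on monomer in chains and are counted with it, so B stays as it was.

Oak and alder carry 0.667 of Wednesday's pre-initiator, which gives a slope of 0.106 min⁻¹. The quantity to carry is the estimated crossing time 7.37 min, the lag plus 0.693 over the slope, at which this line puts B at the even split. Oak stops at 4.0 min and alder at 3.0 min, both earlier than that, so this reckoning has free monomer leading, at 71.3 % in oak and 79.3 % in alder.

The forecast also names free monomer for oak and free monomer for alder, with 73 % and 80 %, a little above this reckoning. It holds that “the rate is roughly proportional to pre-initiator”.

Free monomer leads, at 71.2 % in oak and 79.7 % in alder.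

free monomer + living end → monomer in chains + living end, rate k1*[living end]*[free monomer] (k = 3.60 L mol⁻¹ min⁻¹); pre-initiator → initiator (k = 4.70 min⁻¹); crystals ⇌ monomer in chains, rate k3*(cs3 - [monomer in chains]) while solid is left; crystals form when [monomer in chains] > cs3 (solubility = 41.0 mM, k = 21.0 min⁻¹); free monomer + initiator → living end + monomer in chains (k = 0.440 L mol⁻¹ min⁻¹) At oak's asked time, 94.4 % of the pre-initiator charge stands as living end and 5.60 % as initiator. Oak's time is 0.543 of the estimated crossing time 7.37 min. The same flask read at 10 min, later than the estimated crossing time, has monomer in chains in the lead, with free monomer down to 34.5 %.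

The runs are calculated with made-up constants.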